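My choice of the next run began from a ratio: how much solid Z can put into solution during the life of the reagent J, over how much Z was charged. Z dissolves to Q, Q meets J to give the product E, J also decays by itself to X, and crystals D form when E passes its solubility.

Z 0.68 M; J 1.50 equiv; time 25 s

1. E and D together at 25 s, in percent of the Z charged
2. the change that raises the amount of E and D together at 25 s, in percent of the Z charged most ("none" if none brings more than 2 percentage points) (spring / summer / dusk / midnight / none)
3. amount of E and D together at 25 s, in percent of the Z charged, after dusk

    Z ⇌ Q, rate k1*(cs1 - [Q]) while solid is left; crystals form when [Q] > cs1 (cs1 = 0.28 M, k1 = 0.60 s⁻¹)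
    Q + J → E (k2 = 1.4 L mol⁻¹ s⁻¹)
    J → X (k3 = 0.20 s⁻¹)
    D ⇌ E, rate k4*(cs4 - [E]) while solid is left; crystals form when [E] > cs4 (cs4 = 0.52 M, k4 = 1.4 s⁻¹)

Into an empty solution Z feeds at most 0.168 M s⁻¹, and J lives on average 5.00 s by its decay, so the ratio was 124%. But J as charged pulls Q away at 1.43 s⁻¹, faster than the dissolving coefficient 0.60 s⁻¹, so I held Q at the balance of feed and pull (a quasi-steady state) and summed the share of J that reaches E as J falls. That brought in a second rate, hold, the dissolving coefficient plus 1.4 L mol⁻¹ s⁻¹ times feed times life: 1.78 s⁻¹. The ratio times the log of one plus pull over hold gave 72.9%. I called this the reach, the E that J can make, in percent of the Z charged, if Q stood at that balance from the first moment.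

Q starts from nothing, so I took the reach as a ceiling: E and D together below 72.9%. No constant of step 4 enters it, so spring and summer scored nothing. Doubling the solubility of Z gave a reach of 97.5%, a ceiling of 97.5% after dusk. Doubling J gave a reach of 118%, more than the charge, so in my reckoning Z caps it there. I would charge for midnight.

The forecast gave 62%, then 81% after dusk, and chose midnight, holding that “doubling J keeps reagent alive until all the Z is in”. Its figures are values, and mine were ceilings above them.

The simulation gave 63.9%, then 80.6% after dusk, and midnight as best, worth 32 percentage points against 17 points for dusk and 0 points for spring.

The ceiling held, 9 points above the result. E and D stopped at 63.9% because J decayed while the low solubility of Q held back the feed: the run without the decay gave >99.9%, and the run without that solubility limit, which is a part of the cause, gave 93.2%. For the same flask with 0.380 equiv of J, the reach is 22.9%, and the computed result there is 18.8%.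

(The rate constants are those of an exercise, and the outcome is calculated.)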